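**Plan** (numbering: C1 = CO2H carbon, C3–C6 = ring carbons, O2 on C3, O1 on C6, C7=C8 = side-chain alkene, C10 = side-chain stereocentre)
- Retrosynthesis: cut O1–C6 of the 1,2-dioxane (C3 hydroperoxide onto a C6 cation), then C6–C7 (alkenyl metal + C6 ethyl ketone), then rejoin C1 and C6 as the C1=C6 bond of a cyclohexene, the Birch product of 1,3-diethylbenzene.
- Enabling feature: C6 is tertiary and allylic to C7=C8, so ionisation gives a C6–C7–C8 allyl cation that the hydroperoxide on C3 reaches 6-exo, closing the ring O1, O2, C3, C4, C5, C6.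
- Forward: dearomatise 1,3-diethylbenzene (its six ring carbons and two ethyl groups become C1–C6 and the C4/C6 ethyls), hydroborate, invert C3–O, open the temporary C1=C6 bond by ozonolysis, add the alkenyl chain at C6, bring in O2–O1 at C3, close the dioxane, oxidise C1.
- Stereochemistry: C4 (and C3) from IpcBH2 hydroboration; C3 then passes through two inversions (Mitsunobu, SN2 by HOO−); C10 from Cu-catalysed conjugate addition; (E)-C7=C8 from Zr-catalysed carboalumination; C6 in the ring closure.
- C6 is the one centre without firm control: the closure is expected to give both C6 epimers, to be separated, with the unwanted one recycled.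

Key step: step 16

Assumption: the facial sense of the two reagent-controlled steps (IpcBH2 from (−)-α-pinene in step 2, (R)-Tol-BINAP/CuI in step 7) is assigned by analogy with 1-alkylcyclohexenes and (E)-alk-2-enoates; if either proves opposite, the antipodal reagent or ligand is to be used.

**Step 1**
Reactants: 1 1,3-diethylbenzene
Product: 2 1,5-diethylcyclohexa-1,4-diene
Conditions: Li, NH3(l), THF, EtOH, −78 to −33 °C
Reagents that add atoms: none
Why: Birch reduction of a 1,3-dialkylbenzene leaves both alkyl groups on sp2 carbons of the 1,4-diene, so the arene's ring carbons and ethyl groups become C1–C6 and the C4/C6 ethyl groups (dearomatisation).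

**Step 2**
Reactants: 2 1,5-diethylcyclohexa-1,4-diene
Product: 3 [(1R,6R)-4,6-diethylcyclohex-3-en-1-yl](isopinocampheyl)borane (Ipc from (−)-α-pinene; B trans to the adjacent ethyl)
Conditions: IpcBH2 (1.0 equiv, freed from its TMEDA adduct with BF3·OEt2), Et2O, −25 °C; crystallisation at −35 °C
Reagents that add atoms: monoisopinocampheylborane, B[C@H]1C[C@H]2C[C@@H]([C@@H]1C)C2(C)C
Why: Asymmetric hydroboration of one of the two equivalent ring alkenes (faces enantiotopic) adds H to the ethyl-bearing carbon and B to the CH carbon syn, so B is trans to ethyl; the Ipc group selects the face and sets C4 (R) and C3 (R), and crystallisation of the dialkylborane should raise optical purity.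

**Step 3**
Reactants: 3 [(1R,6R)-4,6-diethylcyclohex-3-en-1-yl](isopinocampheyl)borane
Product: 4 (1R,6R)-4,6-diethylcyclohex-3-en-1-ol (OH trans to the adjacent ethyl)
Conditions: NaOH (3 M aq.), H2O2 (30%), THF, 0 °C to rt
Reagents that add atoms: hydrogen peroxide, OO
Why: Alkaline peroxide oxidation of the C–B bond proceeds with retention (organoborane oxidation) and should leave the remaining trisubstituted ring alkene untouched.

**Step 4**
Reactants: 4 (1R,6R)-4,6-diethylcyclohex-3-en-1-ol
Product: 5 (1S,6R)-4,6-diethylcyclohex-3-en-1-yl benzoate (ester cis to the adjacent ethyl)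
Conditions: PhCO2H, PPh3, DIAD, toluene, 0 °C to rt
Reagents that add atoms: benzoic acid, OC(=O)c1ccccc1
Why: Mitsunobu esterification displaces the alkoxyphosphonium ion by benzoate in an SN2 step, which inverts the carbinol centre to the configuration needed for the later SN2 entry of the peroxide oxygen and protects it at the same time.

**Step 5**
Reactants: 5 (1S,6R)-4,6-diethylcyclohex-3-en-1-yl benzoate
Product: 8 (3S,4R)-4-ethyl-1-hydroxy-6-oxooctan-3-yl benzoate, via ozonide 6 (not isolated), via keto aldehyde 7 (not isolated)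
Conditions: O3, CH2Cl2, −78 °C; PPh3, −78 °C to rt; then NaBH(OAc)3, AcOH, rt
Reagents that add atoms: ozone, [O-][O+]=O
Why: Ozonolysis cleaves the C1=C6 ring bond, which is absent from the target, to the C6 ethyl ketone and the C1 aldehyde, and NaBH(OAc)3 reduces only the aldehyde (chemoselective hydride reduction) in the same flask before the β-benzoyloxy aldehyde can eliminate.

**Step 6**
Reactants: 8 (3S,4R)-4-ethyl-1-hydroxy-6-oxooctan-3-yl benzoate
Product: 9 (3S,4R)-1-[(tert-butyldiphenylsilyl)oxy]-4-ethyl-6-oxooctan-3-yl benzoate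
Conditions: TBDPSCl, imidazole, CH2Cl2, 0 °C
Reagents that add atoms: tert-butyl(chloro)diphenylsilane, CC(C)(C)[Si](Cl)(c1ccccc1)c1ccccc1
Why: Silylation of the primary alcohol keeps C1 at the alcohol oxidation level, so that no carbonyl group lies β to the later C3 leaving group.

**Step 7**
Reactants: 10 methyl (E)-pent-2-enoate
Product: 11 methyl (S)-3-ethylheptanoate
Conditions: n-BuMgBr, CuI (2 mol%), (R)-Tol-BINAP (3 mol%), t-BuOMe, −40 °C
Reagents that add atoms: butylmagnesium bromide, CCCC[Mg]Br
Why: Copper-catalysed asymmetric conjugate addition of the Grignard reagent to the (E)-enoate, in which the chiral copper–phosphine complex selects the enoate face and sets C10 (S).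

**Step 8**
Reactants: 11 methyl (S)-3-ethylheptanoate
Product: 12 (S)-3-ethylheptanal
Conditions: i-Bu2AlH (1.05 equiv), CH2Cl2, −78 °C
Reagents that add atoms: none
Why: Partial ester reduction stops at the aluminium hemiacetal at −78 °C and gives the aldehyde on work-up; the β-stereocentre cannot epimerise.

**Step 9**
Reactants: 12 (S)-3-ethylheptanal
Product: 13 (S)-4-ethyloct-1-yne
Conditions: dimethyl (1-diazo-2-oxopropyl)phosphonate, K2CO3, MeOH, 0 °C to rt
Reagents that add atoms: dimethyl (1-diazo-2-oxopropyl)phosphonate, CC(=O)C(=[N+]=[N-])P(=O)(OC)OC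
Why: Ohira–Bestmann homologation converts the aldehyde into the terminal alkyne under mild base.

**Step 10**
Reactants: 13 (S)-4-ethyloct-1-yne
Product: 15 (1E,4S)-4-ethyl-1-iodo-2-methyloct-1-ene, via alkenylalane 14 (not isolated)
Conditions: Me3Al (2 equiv), Cp2ZrCl2 (0.25 equiv), CH2Cl2, 0 °C to rt; then I2, THF, −30 °C
Reagents that add atoms: trimethylaluminium, C[Al](C)C; iodine, II
Why: Zirconium-catalysed carboalumination (Negishi) adds methyl and aluminium syn across the alkyne with methyl on the internal carbon, and iodinolysis with retention fixes the (E)-trisubstituted C7=C8 geometry.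

**Step 11**
Reactants: 15 (1E,4S)-4-ethyl-1-iodo-2-methyloct-1-ene; 9 (3S,4R)-1-[(tert-butyldiphenylsilyl)oxy]-4-ethyl-6-oxooctan-3-yl benzoate
Product: 18 (3S,4R,7E,10S)-1-[(tert-butyldiphenylsilyl)oxy]-4,6,10-triethyl-6-hydroxy-8-methyltetradec-7-en-3-yl benzoate (both C6 epimers), via alkenyllithium 16 (not isolated), via alkenylcerium dichloride 17 (not isolated)
Conditions: 15 (1.2 equiv), t-BuLi (2 equiv per 15), Et2O, −78 °C; CeCl3, THF, −78 °C; then 9, −78 °C
Reagents that add atoms: none
Why: Iodine–lithium exchange with retention of alkene geometry, transmetalation to the weakly basic organocerium reagent and 1,2-addition to the ethyl ketone (organocerium addition) should spare the benzoate; the configuration of the new C6 carbinol does not matter because C6 is ionised in step 16.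

**Step 12**
Reactants: 18 (3S,4R,7E,10S)-1-[(tert-butyldiphenylsilyl)oxy]-4,6,10-triethyl-6-hydroxy-8-methyltetradec-7-en-3-yl benzoate
Product: 19 (3S,4R,7E,10S)-1-[(tert-butyldiphenylsilyl)oxy]-4,6,10-triethyl-8-methyl-6-[(triethylsilyl)oxy]tetradec-7-en-3-yl benzoate (both C6 epimers)
Conditions: Et3SiOTf, 2,6-lutidine, CH2Cl2, −78 °C
Reagents that add atoms: triethylsilyl trifluoromethanesulfonate, CC[Si](CC)(CC)OS(=O)(=O)C(F)(F)F
Why: Silylation masks the tertiary allylic alcohol so that it cannot displace the C3 mesylate (tetrahydrofuran formation) in steps 14 and 15, and the silyl ether is the latent leaving group of step 16.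

**Step 13**
Reactants: 19 (3S,4R,7E,10S)-1-[(tert-butyldiphenylsilyl)oxy]-4,6,10-triethyl-8-methyl-6-[(triethylsilyl)oxy]tetradec-7-en-3-yl benzoate
Product: 20 (3S,4R,7E,10S)-1-[(tert-butyldiphenylsilyl)oxy]-4,6,10-triethyl-8-methyl-6-[(triethylsilyl)oxy]tetradec-7-en-3-ol (both C6 epimers)
Conditions: i-Bu2AlH (2.5 equiv), CH2Cl2, −78 °C
Reagents that add atoms: none
Why: Reductive cleavage of the benzoate by the aluminium hydride frees the C3 alcohol without base, and both silyl ethers should survive.

**Step 14**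
Reactants: 20 (3S,4R,7E,10S)-1-[(tert-butyldiphenylsilyl)oxy]-4,6,10-triethyl-8-methyl-6-[(triethylsilyl)oxy]tetradec-7-en-3-ol
Product: 21 (3S,4R,7E,10S)-1-[(tert-butyldiphenylsilyl)oxy]-4,6,10-triethyl-8-methyl-6-[(triethylsilyl)oxy]tetradec-7-en-3-yl methanesulfonate (both C6 epimers)
Conditions: MsCl, Et3N, CH2Cl2, −20 to 0 °C
Reagents that add atoms: methanesulfonyl chloride, CS(=O)(=O)Cl
Why: Sulfonylation at oxygen activates C3 with retention of configuration.

**Step 15**
Reactants: 21 (3S,4R,7E,10S)-1-[(tert-butyldiphenylsilyl)oxy]-4,6,10-triethyl-8-methyl-6-[(triethylsilyl)oxy]tetradec-7-en-3-yl methanesulfonate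
Product: 22 (3R,4R,7E,10S)-1-[(tert-butyldiphenylsilyl)oxy]-4,6,10-triethyl-8-methyl-6-[(triethylsilyl)oxy]tetradec-7-en-3-yl hydroperoxide (both C6 epimers)
Conditions: H2O2 (50% aq., large excess), KOH, MeOH/THF, 0 °C to rt
Reagents that add atoms: hydrogen peroxide, OO
Why: SN2 displacement of the secondary mesylate by hydroperoxide anion (alkyl hydroperoxide synthesis from sulfonates) inverts C3 to (R), and the excess of H2O2 suppresses dialkyl peroxide formation.

**Step 16**
Reactants: 22 (3R,4R,7E,10S)-1-[(tert-butyldiphenylsilyl)oxy]-4,6,10-triethyl-8-methyl-6-[(triethylsilyl)oxy]tetradec-7-en-3-yl hydroperoxide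
Product: 23 tert-butyl{2-[(3R,4R,6R)-4,6-diethyl-6-[(1E,4S)-4-ethyl-2-methyloct-1-en-1-yl]-1,2-dioxan-3-yl]ethoxy}diphenylsilane
Conditions: CSA (0.2 equiv), CH2Cl2 (0.01 M), −20 to 0 °C
Reagents that add atoms: none
Why: The acid ionises the tertiary, allylic C6–OSiEt3 bond (directly or after silyl transfer to the hydroperoxide) to the C6–C7–C8 allyl cation, and the terminal oxygen of the C3 hydroperoxide captures it at C6 with loss of Et3SiOH, which forms the O1–C6 bond and the 1,2-dioxane in one event. The closest known reaction type is the acid-mediated alkylation of hydroperoxides by tertiary carbinols, whose intramolecular form closes 1,2-dioxanes and 1,2-dioxolanes from hydroperoxy tertiary alcohols. The ring closes in the 6-exo mode at the C6 end of the cation; attack at C8 would need an eight-membered ring, so ring size fixes the regiochemistry. The new C6 stereocentre is set under substrate control in a chair-like transition state with the C4 ethyl group equatorial, the C3 arm axial and the (E)-alkenyl end of the planar cation pseudo-equatorial, which puts the C6 ethyl group axial as in the target; this preference is expected to be weak, both C6 epimers of 22 converge on the same cation, and the unwanted C6 epimer of 23 is to be separated and re-ionised under the same acid. The step also needs the (E)-C7=C8 geometry and the O–O bond to survive: capture at low temperature should outrun C7–C8 rotation and proton loss in the cation, and the secondary hydroperoxide has no good migrating group for Hock cleavage under CSA.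

**Step 17**
Reactants: 23 tert-butyl{2-[(3R,4R,6R)-4,6-diethyl-6-[(1E,4S)-4-ethyl-2-methyloct-1-en-1-yl]-1,2-dioxan-3-yl]ethoxy}diphenylsilane
Product: 24 2-[(3R,4R,6R)-4,6-diethyl-6-[(1E,4S)-4-ethyl-2-methyloct-1-en-1-yl]-1,2-dioxan-3-yl]ethan-1-ol
Conditions: Bu4NF, AcOH, THF, 0 °C to rt
Reagents that add atoms: none
Why: Buffered fluoride desilylation frees the primary alcohol under conditions that should ionise neither the tertiary allylic C6–O bond nor attack the peroxide.

**Step 18**
Reactants: 24 2-[(3R,4R,6R)-4,6-diethyl-6-[(1E,4S)-4-ethyl-2-methyloct-1-en-1-yl]-1,2-dioxan-3-yl]ethan-1-ol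
Product: 26 2-[(3R,4R,6R)-4,6-diethyl-6-[(1E,4S)-4-ethyl-2-methyloct-1-en-1-yl]-1,2-dioxan-3-yl]acetic acid, via aldehyde 25 (not isolated)
Conditions: TEMPO (0.2 equiv), PhI(OAc)2 (2.5 equiv), MeCN/H2O, rt
Reagents that add atoms: water, O
Why: Oxoammonium oxidation takes the primary alcohol through the aldehyde hydrate to the acid under near-neutral, non-reducing conditions that should leave the peroxide and the trisubstituted alkene intact.

**Compound list**
1 | 1,3-diethylbenzene | CCc1cccc(CC)c1 | starting material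
2 | 1,5-diethylcyclohexa-1,4-diene | CCC1=CCC=C(CC)C1 | intermediate
3 | [(1R,6R)-4,6-diethylcyclohex-3-en-1-yl](isopinocampheyl)borane | C1[C@@H](CC)[C@H](B[C@H]2C[C@H]3C[C@@H]([C@@H]2C)C3(C)C)CC=C1CC | intermediate
4 | (1R,6R)-4,6-diethylcyclohex-3-en-1-ol | C1[C@@H](CC)[C@H](O)CC=C1CC | intermediate
5 | (1S,6R)-4,6-diethylcyclohex-3-en-1-yl benzoate | C1[C@@H](CC)[C@@H](OC(=O)c2ccccc2)CC=C1CC | intermediate
6 | ozonide of 5, 1,3-diethyl-7,8,9-trioxabicyclo[4.2.1]nonan-4-yl benzoate (benzoate and ethyl carbons as in 5, mixture at the two ozonide carbons) | C1[C@@H](CC)[C@@H](OC(=O)c2ccccc2)CC2OOC1(CC)O2 | intermediate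
7 | (3S,4R)-4-ethyl-1,6-dioxooctan-3-yl benzoate | CCC(=O)C[C@@H](CC)[C@@H](OC(=O)c1ccccc1)CC=O | intermediate
8 | (3S,4R)-4-ethyl-1-hydroxy-6-oxooctan-3-yl benzoate | CCC(=O)C[C@@H](CC)[C@@H](OC(=O)c1ccccc1)CCO | intermediate
9 | (3S,4R)-1-[(tert-butyldiphenylsilyl)oxy]-4-ethyl-6-oxooctan-3-yl benzoate | CCC(=O)C[C@@H](CC)[C@@H](OC(=O)c1ccccc1)CCO[Si](c1ccccc1)(c1ccccc1)C(C)(C)C | intermediate
10 | methyl (E)-pent-2-enoate | CC/C=C/C(=O)OC | starting material
11 | methyl (S)-3-ethylheptanoate | CCCC[C@H](CC)CC(=O)OC | intermediate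
12 | (S)-3-ethylheptanal | CCCC[C@H](CC)CC=O | intermediate
13 | (S)-4-ethyloct-1-yne | CCCC[C@H](CC)CC#C | intermediate
14 | [(1E,4S)-4-ethyl-2-methyloct-1-en-1-yl]dimethylalane | CCCC[C@H](CC)C/C(C)=C/[Al](C)C | intermediate
15 | (1E,4S)-4-ethyl-1-iodo-2-methyloct-1-ene | CCCC[C@H](CC)C/C(C)=C/I | intermediate
16 | [(1E,4S)-4-ethyl-2-methyloct-1-en-1-yl]lithium | CCCC[C@H](CC)C/C(C)=C/[Li] | intermediate
17 | [(1E,4S)-4-ethyl-2-methyloct-1-en-1-yl]cerium dichloride | CCCC[C@H](CC)C/C(C)=C/[Ce](Cl)Cl | intermediate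
18 | (3S,4R,7E,10S)-1-[(tert-butyldiphenylsilyl)oxy]-4,6,10-triethyl-6-hydroxy-8-methyltetradec-7-en-3-yl benzoate (both C6 epimers) | CCCC[C@H](CC)C/C(C)=C/C(O)(CC)C[C@@H](CC)[C@@H](OC(=O)c1ccccc1)CCO[Si](c1ccccc1)(c1ccccc1)C(C)(C)C | intermediate
19 | (3S,4R,7E,10S)-1-[(tert-butyldiphenylsilyl)oxy]-4,6,10-triethyl-8-methyl-6-[(triethylsilyl)oxy]tetradec-7-en-3-yl benzoate (both C6 epimers) | CCCC[C@H](CC)C/C(C)=C/C(O[Si](CC)(CC)CC)(CC)C[C@@H](CC)[C@@H](OC(=O)c1ccccc1)CCO[Si](c1ccccc1)(c1ccccc1)C(C)(C)C | intermediate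
20 | (3S,4R,7E,10S)-1-[(tert-butyldiphenylsilyl)oxy]-4,6,10-triethyl-8-methyl-6-[(triethylsilyl)oxy]tetradec-7-en-3-ol (both C6 epimers) | CCCC[C@H](CC)C/C(C)=C/C(O[Si](CC)(CC)CC)(CC)C[C@@H](CC)[C@@H](O)CCO[Si](c1ccccc1)(c1ccccc1)C(C)(C)C | intermediate
21 | (3S,4R,7E,10S)-1-[(tert-butyldiphenylsilyl)oxy]-4,6,10-triethyl-8-methyl-6-[(triethylsilyl)oxy]tetradec-7-en-3-yl methanesulfonate (both C6 epimers) | CCCC[C@H](CC)C/C(C)=C/C(O[Si](CC)(CC)CC)(CC)C[C@@H](CC)[C@@H](OS(C)(=O)=O)CCO[Si](c1ccccc1)(c1ccccc1)C(C)(C)C | intermediate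
22 | (3R,4R,7E,10S)-1-[(tert-butyldiphenylsilyl)oxy]-4,6,10-triethyl-8-methyl-6-[(triethylsilyl)oxy]tetradec-7-en-3-yl hydroperoxide (both C6 epimers) | CCCC[C@H](CC)C/C(C)=C/C(O[Si](CC)(CC)CC)(CC)C[C@@H](CC)[C@H](OO)CCO[Si](c1ccccc1)(c1ccccc1)C(C)(C)C | intermediate
23 | tert-butyl{2-[(3R,4R,6R)-4,6-diethyl-6-[(1E,4S)-4-ethyl-2-methyloct-1-en-1-yl]-1,2-dioxan-3-yl]ethoxy}diphenylsilane | CCCC[C@H](CC)C/C(C)=C/[C@@]1(CC)C[C@@H](CC)[C@@H](CCO[Si](c2ccccc2)(c2ccccc2)C(C)(C)C)OO1 | intermediate
24 | 2-[(3R,4R,6R)-4,6-diethyl-6-[(1E,4S)-4-ethyl-2-methyloct-1-en-1-yl]-1,2-dioxan-3-yl]ethan-1-ol | CCCC[C@H](CC)C/C(C)=C/[C@@]1(CC)C[C@@H](CC)[C@@H](CCO)OO1 | intermediate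
25 | 2-[(3R,4R,6R)-4,6-diethyl-6-[(1E,4S)-4-ethyl-2-methyloct-1-en-1-yl]-1,2-dioxan-3-yl]acetaldehyde | CCCC[C@H](CC)C/C(C)=C/[C@@]1(CC)C[C@@H](CC)[C@@H](CC=O)OO1 | intermediate
26 | 2-[(3R,4R,6R)-4,6-diethyl-6-[(1E,4S)-4-ethyl-2-methyloct-1-en-1-yl]-1,2-dioxan-3-yl]acetic acid (CNP0229029.2) | CCCC[C@H](CC)C/C(C)=C/[C@@]1(CC)C[C@@H](CC)[C@@H](CC(=O)O)OO1 | target

**Count and risks**
Total step count: 18. Longest linear sequence: 14 steps (steps 1–6 and 11–18, from 1,3-diethylbenzene); the side chain takes steps 7–10 and joins in step 11.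

Step 16 (ring closure). What may go wrong: weak facial discrimination at C6 in the capture of the cation, proton loss from the cation to trienes, and rotation about C7–C8 before capture. Fallback, from 21 back to 23: the cation is trapped intermolecularly instead. Treating 21 with anhydrous H2O2 in Et2O and catalytic CSA should give the open-chain tertiary allylic hydroperoxide (3S,4R,6R,7E,10S)-1-[(tert-butyldiphenylsilyl)oxy]-4,6,10-triethyl-6-hydroperoxy-8-methyltetradec-7-en-3-yl methanesulfonate F1, to be separated from its C6 epimer and the C8 regioisomer. KOt-Bu with 18-crown-6 in THF then closes the ring by intramolecular SN2 displacement of the C3 mesylate with inversion, giving 23. This fallback does not raise the selectivity at C6 either; it only moves the separation of the epimers to an open-chain stage.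

Step 15 (peroxide oxygen at C3). What may go wrong: bimolecular elimination at the β-branched secondary mesylate and slow substitution, and loss of the tertiary silyl ether followed by tetrahydrofuran formation. Fallback, from 21 back to 22: alkylation of a masked hydroperoxide in an aprotic medium followed by unmasking. 21 with 2-methoxypropan-2-yl hydroperoxide and CsOH in DMF should give the perketal tert-butyl{[(3R,4R,7E,10S)-4,6,10-triethyl-3-[(2-methoxypropan-2-yl)peroxy]-8-methyl-6-[(triethylsilyl)oxy]tetradec-7-en-1-yl]oxy}diphenylsilane F2, and mild aqueous acetic acid in THF then releases 22.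

Step 2 (absolute configuration). What may go wrong: incomplete enantiofacial discrimination in the hydroboration, and failure of the dialkylborane to crystallise, which would leave 4 of insufficient optical purity. Fallback, from 4 (as obtained in step 3) back to 4: enzymatic enrichment. Candida antarctica lipase B with vinyl acetate in t-BuOMe should acetylate the (1R) alcohol to (1R,6R)-4,6-diethylcyclohex-3-en-1-yl acetate F3, which is separated from the unreacted (1S,6S) alcohol and returned to 4 with K2CO3 in MeOH.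

**Further compounds**
F1 | step 16 | (3S,4R,6R,7E,10S)-1-[(tert-butyldiphenylsilyl)oxy]-4,6,10-triethyl-6-hydroperoxy-8-methyltetradec-7-en-3-yl methanesulfonate | CCCC[C@H](CC)C/C(C)=C/[C@@](OO)(CC)C[C@@H](CC)[C@@H](OS(C)(=O)=O)CCO[Si](c1ccccc1)(c1ccccc1)C(C)(C)C
F2 | step 15 | tert-butyl{[(3R,4R,7E,10S)-4,6,10-triethyl-3-[(2-methoxypropan-2-yl)peroxy]-8-methyl-6-[(triethylsilyl)oxy]tetradec-7-en-1-yl]oxy}diphenylsilane (both C6 epimers) | CCCC[C@H](CC)C/C(C)=C/C(O[Si](CC)(CC)CC)(CC)C[C@@H](CC)[C@H](OOC(C)(C)OC)CCO[Si](c1ccccc1)(c1ccccc1)C(C)(C)C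
F3 | step 2 | (1R,6R)-4,6-diethylcyclohex-3-en-1-yl acetate | C1[C@@H](CC)[C@H](OC(C)=O)CC=C1CC
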